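**Retrosynthetic overview**

1. Ring A is the tetrahydrofuran carrying the 4-hydroxy-3-methoxyphenyl group (ArCH, O, CH2, ring-fusion CH, ring-fusion C–OAc); ring B carries the 3,4-dimethoxyphenyl group. Target 20 ⇐ 19 ⇐ 18 by late O-acetylation and phenol debenzylation.
2. Ring A is closed last, at the bond between the oxygen-bearing ring-fusion carbon and the benzylic ArCH–O carbon. A Norrish–Yang photocyclisation of ring B ketone 16 joins these two acceptor-type carbons by radical–radical coupling and sets both of their stereocentres.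
3. Enabling feature: the acetoxy-bearing ring-fusion carbon is a masked ketone of ring B. The ring A oxygen stands γ to it (no hydrogen) and the benzylic carbon δ, so the excited carbonyl can only take a hydrogen from the ArCH2–O group (1,6-transfer), and the 1,5-biradical closes the five-membered ring A.
4. Ring B is formed first (step 7) by gold-catalysed alkyne oxidation/O–H insertion of anti-homopropargylic alcohol 14. Alcohol 14 comes from the Marshall allenylzinc addition of mesylate 11 to veratraldehyde 12, which sets both ring B stereocentres.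
5. 11 ⇐ asymmetric transfer hydrogenation of ynone 8 ⇐ Weinreb amide 4 ⇐ alcohol 1 + chloroamide 2 + alkyne 5. Ring order: B, then A.

Key step: step 8

Assumption: the sense of induction in step 3 is taken to follow that of alkynyl methyl ketones (alkynyl group in the place of the aryl group of acetophenone); should the α-alkoxy group reverse it, the (S,S)-catalyst is used. Ring positions are numbered as 3,7-dioxabicyclo[3.3.0]octane with the oxygen-bearing ring-fusion carbon as C1.

**Route**

Step 1
Reactants: 1 4-(benzyloxy)-3-methoxybenzyl alcohol; 2 2-chloro-N-methoxy-N-methylacetamide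
Product: 4 2-{[4-(benzyloxy)-3-methoxybenzyl]oxy}-N-methoxy-N-methylacetamide, via sodium alkoxide 3 (not isolated)
Conditions: NaH, THF, 0 °C; then 2, n-Bu4NI (cat.), 0 °C → rt
Reagents that add atoms: none
Why: Williamson ether synthesis, in which the primary benzylic alkoxide displaces chloride from the α-chloro amide by SN2 while the N-methoxy-N-methyl amide does not acylate the alkoxide; no stereocentre is formed.

Step 2
Reactants: 4 2-{[4-(benzyloxy)-3-methoxybenzyl]oxy}-N-methoxy-N-methylacetamide; 5 ethynyltrimethylsilane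
Product: 8 1-{[4-(benzyloxy)-3-methoxybenzyl]oxy}-4-(trimethylsilyl)but-3-yn-2-one, via lithium (trimethylsilyl)acetylide 6 (not isolated), via tetrahedral lithium alkoxide 7 (not isolated)
Conditions: 5, n-BuLi, THF, −78 °C; then 4, −78 → 0 °C; aq. NH4Cl
Reagents that add atoms: none
Why: Weinreb ketone synthesis, in which the acetylide adds only once because the lithium chelate 7 persists until the aqueous quench releases the ynone; no stereocentre is formed.

Step 3
Reactants: 8 1-{[4-(benzyloxy)-3-methoxybenzyl]oxy}-4-(trimethylsilyl)but-3-yn-2-one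
Product: 9 (S)-1-{[4-(benzyloxy)-3-methoxybenzyl]oxy}-4-(trimethylsilyl)but-3-yn-2-ol
Conditions: Ru[(R,R)-TsDPEN](p-cymene) (1 mol %), i-PrOH, rt
Reagents that add atoms: none
Why: Noyori asymmetric transfer hydrogenation of an alkynyl ketone, in which the ruthenium hydride/N–H pair delivers hydrogen to one carbonyl face with the alkynyl group beside the η6-arene, so the (R,R)-catalyst should give the (S)-carbinol (CH2O outranks the alkyne in the CIP order) without reducing the alkyne.

Step 4
Reactants: 9 (S)-1-{[4-(benzyloxy)-3-methoxybenzyl]oxy}-4-(trimethylsilyl)but-3-yn-2-ol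
Product: 10 (S)-1-{[4-(benzyloxy)-3-methoxybenzyl]oxy}but-3-yn-2-ol
Conditions: K2CO3 (cat.), MeOH, 0 °C → rt
Reagents that add atoms: none
Why: Protodesilylation of the alkynyl C–Si bond by catalytic methoxide, which leaves the carbinol centre and both benzyl ethers untouched.

Step 5
Reactants: 10 (S)-1-{[4-(benzyloxy)-3-methoxybenzyl]oxy}but-3-yn-2-ol
Product: 11 (S)-1-{[4-(benzyloxy)-3-methoxybenzyl]oxy}but-3-yn-2-yl methanesulfonate
Conditions: MsCl, Et3N, CH2Cl2, −78 °C
Reagents that add atoms: methanesulfonyl chloride CS(=O)(=O)Cl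
Why: O-Sulfonylation of the secondary propargylic alcohol with retention, giving the leaving group for the SN2' oxidative addition of step 6 (the mesylate is used without storage).

Step 6
Reactants: 11 (S)-1-{[4-(benzyloxy)-3-methoxybenzyl]oxy}but-3-yn-2-yl methanesulfonate; 12 3,4-dimethoxybenzaldehyde
Product: 14 (1S,2R)-2-({[4-(benzyloxy)-3-methoxybenzyl]oxy}methyl)-1-(3,4-dimethoxyphenyl)but-3-yn-1-ol, via allenylzinc 13 (not isolated)
Conditions: Pd(OAc)2 (5 mol %), PPh3 (5 mol %), Et2Zn (3 equiv), THF, −78 → −20 °C; aq. NH4Cl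
Reagents that add atoms: none
Why: Marshall propargylation, in which zerovalent palladium displaces the mesylate anti (SN2'), transmetalation with Et2Zn gives the axially chiral allenylzinc 13, and its addition to the aldehyde through a cyclic SE2' transition state transfers the chirality (net inversion at the propargylic carbon) and places aryl and CH2OR anti, setting both stereocentres of the anti adduct (the minor syn isomer is removed by chromatography).

Step 7
Reactants: 14 (1S,2R)-2-({[4-(benzyloxy)-3-methoxybenzyl]oxy}methyl)-1-(3,4-dimethoxyphenyl)but-3-yn-1-ol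
Product: 16 (4R,5S)-4-({[4-(benzyloxy)-3-methoxybenzyl]oxy}methyl)-5-(3,4-dimethoxyphenyl)dihydrofuran-3(2H)-one, via α-oxo gold carbene 15 (not isolated)
Conditions: Ph3PAuNTf2 (5 mol %), 8-methylquinoline N-oxide (1.3 equiv), 1,2-dichloroethane, rt
Reagents that add atoms: 8-methylquinoline N-oxide Cc1cccc2ccc[n+]([O-])c12
Why: Gold-catalysed alkyne oxidation with intramolecular O–H insertion, in which the N-oxide adds to the gold-activated terminal alkyne at the internal carbon, loss of 8-methylquinoline gives carbene 15, and the secondary hydroxyl captures the carbene carbon to close ring B as the 4,5-trans tetrahydrofuran-3-one without touching the two stereocentres under acid-free conditions.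

Step 8
Reactants: 16 (4R,5S)-4-({[4-(benzyloxy)-3-methoxybenzyl]oxy}methyl)-5-(3,4-dimethoxyphenyl)dihydrofuran-3(2H)-one
Product: 18 (1S,2R,5R,6S)-2-[4-(benzyloxy)-3-methoxyphenyl]-6-(3,4-dimethoxyphenyl)-3,7-dioxabicyclo[3.3.0]octan-1-ol, via 1,5-biradical 17 (not isolated)
Conditions: hν (300 nm, Pyrex), degassed benzene (0.01 M), rt
Reagents that add atoms: none
Why: n→π* excitation of the ring B ketone gives the triplet, whose oxygen abstracts one of the benzylic, ether-activated hydrogens of the ArCH2–O group through a seven-membered transition state (1,6-hydrogen transfer), and the resulting 1,5-biradical 17 (ketyl carbon and α-alkoxybenzyl carbon) collapses by radical–radical coupling to the bond between the two oxygenated carbons. The closest known reaction type is the Norrish–Yang cyclisation of β-alkoxy ketones to tetrahydrofuran-3-ols, which is established for 4-(benzyloxymethyl)tetrahydrofuran-3-ones giving 1-hydroxy-2,6-diaryl furofurans. Ring A is closed by 1,5-biradical recombination, formally a 5-exo attack of the benzylic radical on the ketyl carbon across the CH2–O–CH tether. The carbinol stereocentre is fixed by the existing stereocentre that carries the tether, because the short tether can reach only the ketyl face cis to it (cis-fused bicycle, hydroxyl cis to the ring-fusion hydrogen and to the dimethoxyphenyl group), and the benzylic stereocentre is set by the preference of the aryl group for the convex (exo) face of the closing biradical, away from ring B. The step needs δ-hydrogen abstraction to win over Norrish type 1 α-cleavage and over other C–H bonds, which is secured by the weak, doubly activated benzylic C–H held in a 1,6 relation to the carbonyl oxygen, by the absence of any γ-hydrogen on the tether (the γ atom is the ether oxygen), and by the fact that the other benzylic hydrogen lies in ring B itself and cannot reach the oxygen.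

Step 9
Reactants: 18 (1S,2R,5R,6S)-2-[4-(benzyloxy)-3-methoxyphenyl]-6-(3,4-dimethoxyphenyl)-3,7-dioxabicyclo[3.3.0]octan-1-ol
Product: 19 (1S,2R,5R,6S)-2-[4-(benzyloxy)-3-methoxyphenyl]-6-(3,4-dimethoxyphenyl)-3,7-dioxabicyclo[3.3.0]octan-1-yl acetate
Conditions: Ac2O, DMAP, Et3N, CH2Cl2, rt → 40 °C
Reagents that add atoms: acetic anhydride CC(=O)OC(C)=O
Why: DMAP-catalysed acylation (nucleophilic catalysis through the N-acetylpyridinium ion) of the only free hydroxyl, the tertiary ring-fusion alcohol on the convex face, under base-only conditions that do not ionise the benzylic ethers, so no stereocentre changes.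

Step 10
Reactants: 19 (1S,2R,5R,6S)-2-[4-(benzyloxy)-3-methoxyphenyl]-6-(3,4-dimethoxyphenyl)-3,7-dioxabicyclo[3.3.0]octan-1-yl acetate
Product: 20 (1S,2R,5R,6S)-6-(3,4-dimethoxyphenyl)-2-(4-hydroxy-3-methoxyphenyl)-3,7-dioxabicyclo[3.3.0]octan-1-yl acetate
Conditions: H2 (1 atm), Pd/C (10 %), EtOAc, rt
Reagents that add atoms: none
Why: Catalytic hydrogenolysis of the aryl benzyl ether, which should be much faster in ethyl acetate than cleavage of the dialkyl benzylic C–O bonds of the furofuran and leaves the tertiary acetate and all four stereocentres unaffected.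

**Compound list**

1 | 4-(benzyloxy)-3-methoxybenzyl alcohol | COc1cc(CO)ccc1OCc1ccccc1 | starting material
2 | 2-chloro-N-methoxy-N-methylacetamide | CON(C)C(=O)CCl | starting material
3 | sodium [4-(benzyloxy)-3-methoxyphenyl]methanolate | COc1cc(C[O-])ccc1OCc1ccccc1.[Na+] | intermediate (not isolated)
4 | 2-{[4-(benzyloxy)-3-methoxybenzyl]oxy}-N-methoxy-N-methylacetamide | COc1cc(COCC(=O)N(C)OC)ccc1OCc1ccccc1 | intermediate
5 | ethynyltrimethylsilane | C#C[Si](C)(C)C | starting material
6 | lithium (trimethylsilyl)acetylide | [Li]C#C[Si](C)(C)C | intermediate (not isolated)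
7 | tetrahedral lithium alkoxide (acetylide adduct of 4, lithium chelated by the N-methoxy group) | COc1cc(COCC(O[Li])(C#C[Si](C)(C)C)N(C)OC)ccc1OCc1ccccc1 | intermediate (not isolated)
8 | 1-{[4-(benzyloxy)-3-methoxybenzyl]oxy}-4-(trimethylsilyl)but-3-yn-2-one | COc1cc(COCC(=O)C#C[Si](C)(C)C)ccc1OCc1ccccc1 | intermediate
9 | (S)-1-{[4-(benzyloxy)-3-methoxybenzyl]oxy}-4-(trimethylsilyl)but-3-yn-2-ol | COc1cc(COC[C@@H](O)C#C[Si](C)(C)C)ccc1OCc1ccccc1 | intermediate
10 | (S)-1-{[4-(benzyloxy)-3-methoxybenzyl]oxy}but-3-yn-2-ol | COc1cc(COC[C@@H](O)C#C)ccc1OCc1ccccc1 | intermediate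
11 | (S)-1-{[4-(benzyloxy)-3-methoxybenzyl]oxy}but-3-yn-2-yl methanesulfonate | COc1cc(COC[C@H](C#C)OS(C)(=O)=O)ccc1OCc1ccccc1 | intermediate
12 | 3,4-dimethoxybenzaldehyde (veratraldehyde) | COc1ccc(C=O)cc1OC | starting material
13 | (P)-(4-{[4-(benzyloxy)-3-methoxybenzyl]oxy}buta-1,2-dien-1-yl)(ethyl)zinc (zinc anti to the departed mesylate) | CC[Zn]C([H])=[C@@]=C([H])COCc1ccc(OCc2ccccc2)c(OC)c1 | intermediate (not isolated)
14 | (1S,2R)-2-({[4-(benzyloxy)-3-methoxybenzyl]oxy}methyl)-1-(3,4-dimethoxyphenyl)but-3-yn-1-ol (anti) | COc1cc(COC[C@@H](C#C)[C@@H](c2ccc(OC)c(OC)c2)O)ccc1OCc1ccccc1 | intermediate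
15 | α-oxo gold carbene (triphenylphosphine-gold carbene at the former alkyne terminus, triflimide counter-ion) | COc1cc(COC[C@@H](C(=O)C=[Au][P+](c2ccccc2)(c2ccccc2)c2ccccc2)[C@@H](c2ccc(OC)c(OC)c2)O)ccc1OCc1ccccc1.O=S(=O)([N-]S(=O)(=O)C(F)(F)F)C(F)(F)F | intermediate (not isolated)
16 | (4R,5S)-4-({[4-(benzyloxy)-3-methoxybenzyl]oxy}methyl)-5-(3,4-dimethoxyphenyl)dihydrofuran-3(2H)-one (4,5-trans) | COc1cc(COC[C@@H]2[C@@H](c3ccc(OC)c(OC)c3)OCC2=O)ccc1OCc1ccccc1 | intermediate
17 | 1,5-biradical (ring B ketyl carbon and α-alkoxybenzyl carbon) | COc1cc([CH]OC[C@@H]2[C@@H](c3ccc(OC)c(OC)c3)OC[C]2O)ccc1OCc1ccccc1 | intermediate (not isolated)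
18 | (1S,2R,5R,6S)-2-[4-(benzyloxy)-3-methoxyphenyl]-6-(3,4-dimethoxyphenyl)-3,7-dioxabicyclo[3.3.0]octan-1-ol (cis-fused, both aryl groups exo) | COc1cc([C@H]2OC[C@@H]3[C@@H](c4ccc(OC)c(OC)c4)OC[C@]23O)ccc1OCc1ccccc1 | intermediate
19 | (1S,2R,5R,6S)-2-[4-(benzyloxy)-3-methoxyphenyl]-6-(3,4-dimethoxyphenyl)-3,7-dioxabicyclo[3.3.0]octan-1-yl acetate | COc1cc([C@H]2OC[C@@H]3[C@@H](c4ccc(OC)c(OC)c4)OC[C@]23OC(C)=O)ccc1OCc1ccccc1 | intermediate
20 | (1S,2R,5R,6S)-6-(3,4-dimethoxyphenyl)-2-(4-hydroxy-3-methoxyphenyl)-3,7-dioxabicyclo[3.3.0]octan-1-yl acetate | COc1cc([C@H]2OC[C@@H]3[C@@H](c4ccc(OC)c(OC)c4)OC[C@]23OC(C)=O)ccc1O | target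

**Step count and risks**

Total step count: 10. Longest linear sequence: 10 steps (1 → 20); compounds 2, 5 and 12 enter as commercial materials.

Steps most likely to fail:

Step 8. The triplet ketone may be deactivated by charge transfer from the two electron-rich arenes or lost through Norrish type 1 α-cleavage before the δ-hydrogen is abstracted, and the biradical may collapse with poor facial selectivity at the benzylic carbon. The fallback sets out from 16 and comes back at 18; it is ionic instead of photochemical, and ring A is still closed last, now at the benzylic C–O bond. Alcohol 1 is converted with Ph3P·HBr (MeCN, reflux) into [4-(benzyloxy)-3-methoxybenzyl]triphenylphosphonium bromide F1, which KN(SiMe3)2 (THF, −78 °C) turns into the ylide F2. Wittig olefination of 16 should give the 3-arylidene tetrahydrofuran F3; either alkene geometry serves. Dihydroxylation (OsO4 cat., N-methylmorpholine N-oxide, acetone–water) from the face anti to the neighbouring CH2OR group should give the diol F4, in which the tertiary oxygen already has the configuration of 18. Camphorsulfonic acid in CH2Cl2 with 1,3,5-trimethoxybenzene as cation scavenger then ionises the secondary benzylic alcohol. The ether oxygen of the side chain closes ring A on the cation from the side that places the aryl group exo, and the 4-(benzyloxy)-3-methoxybenzyl group leaves from the oxonium ion as a stabilised cation (debenzylative cycloetherification), which returns 18.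

Step 6. Chirality transfer may be incomplete (racemisation of the allenylzinc before addition), and the anti/syn selectivity may be modest with an aromatic aldehyde. The fallback sets out from 9 and comes back at 14; it uses an isolable, configurationally stable allenylboron reagent and a closed transition state. Alcohol 9 is converted (ClCO2Me, pyridine, CH2Cl2) into the methyl carbonate F5. Copper-catalysed anti-SN2' borylation (CuCl, NaO-t-Bu, Xantphos, B2pin2, THF) should give the axially chiral allenylboronate F6. Its thermal addition to 12 through a six-membered transition state should give the anti silylated homopropargylic alcohol F7, with chirality transfer in the same sense as in step 6. K2CO3 in MeOH removes the silyl group and returns 14.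

Step 7. The α-oxo gold carbene may be diverted by the ether oxygen of the benzylic side chain (oxonium ylide formation and benzyl shift) or oxidised further by a second N-oxide, and the electron-rich benzylic alcohol may ionise at the Lewis-acidic metal. The fallback sets out from 14 and comes back at 16 without a carbene. Alkynol cycloisomerisation through a molybdenum vinylidene (Mo(CO)6, Et3N, Et2O, hν) should give the 2,3-dihydrofuran F8. Hydroboration–oxidation (BH3·THF; NaOH, H2O2) places the hydroxyl on the carbon β to the ring oxygen, anti to the neighbouring substituent, to give the tetrahydrofuran-3-ol F9. Dess–Martin periodinane oxidation returns ketone 16.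

**Further compounds**

F1 | step 8 | [4-(benzyloxy)-3-methoxybenzyl]triphenylphosphonium bromide | COc1cc(C[P+](c2ccccc2)(c2ccccc2)c2ccccc2)ccc1OCc1ccccc1.[Br-]
F2 | step 8 | [4-(benzyloxy)-3-methoxybenzylidene]triphenylphosphorane | COc1cc(C=P(c2ccccc2)(c2ccccc2)c2ccccc2)ccc1OCc1ccccc1
F3 | step 8 | (2S,3R)-4-[4-(benzyloxy)-3-methoxybenzylidene]-3-({[4-(benzyloxy)-3-methoxybenzyl]oxy}methyl)-2-(3,4-dimethoxyphenyl)tetrahydrofuran (alkene geometry not defined) | COc1cc(COC[C@@H]2[C@@H](c3ccc(OC)c(OC)c3)OCC2=Cc2ccc(OCc3ccccc3)c(OC)c2)ccc1OCc1ccccc1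
F4 | step 8 | (3S,4R,5S)-3-{[4-(benzyloxy)-3-methoxyphenyl](hydroxy)methyl}-4-({[4-(benzyloxy)-3-methoxybenzyl]oxy}methyl)-5-(3,4-dimethoxyphenyl)tetrahydrofuran-3-ol (secondary carbinol configuration not defined) | COc1cc(COC[C@@H]2[C@@H](c3ccc(OC)c(OC)c3)OC[C@]2(O)C(O)c2ccc(OCc3ccccc3)c(OC)c2)ccc1OCc1ccccc1
F5 | step 6 | (S)-1-{[4-(benzyloxy)-3-methoxybenzyl]oxy}-4-(trimethylsilyl)but-3-yn-2-yl methyl carbonate | COc1cc(COC[C@H](C#C[Si](C)(C)C)OC(=O)OC)ccc1OCc1ccccc1
F6 | step 6 | (M)-2-[4-{[4-(benzyloxy)-3-methoxybenzyl]oxy}-1-(trimethylsilyl)buta-1,2-dien-1-yl]-4,4,5,5-tetramethyl-1,3,2-dioxaborolane (boron anti to the departed carbonate) | CC1(C)OB(OC1(C)C)C([Si](C)(C)C)=[C@@]=C([H])COCc1ccc(OCc2ccccc2)c(OC)c1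
F7 | step 6 | (1S,2R)-2-({[4-(benzyloxy)-3-methoxybenzyl]oxy}methyl)-1-(3,4-dimethoxyphenyl)-4-(trimethylsilyl)but-3-yn-1-ol | COc1cc(COC[C@@H](C#C[Si](C)(C)C)[C@@H](c2ccc(OC)c(OC)c2)O)ccc1OCc1ccccc1
F8 | step 7 | (2S,3R)-3-({[4-(benzyloxy)-3-methoxybenzyl]oxy}methyl)-2-(3,4-dimethoxyphenyl)-2,3-dihydrofuran | COc1cc(COC[C@@H]2[C@@H](c3ccc(OC)c(OC)c3)OC=C2)ccc1OCc1ccccc1
F9 | step 7 | (3S,4S,5S)-4-({[4-(benzyloxy)-3-methoxybenzyl]oxy}methyl)-5-(3,4-dimethoxyphenyl)tetrahydrofuran-3-ol | COc1cc(COC[C@@H]2[C@@H](c3ccc(OC)c(OC)c3)OC[C@H]2O)ccc1OCc1ccccc1
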